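Ring B is cut at C1–C2 and C5–C6. The adjacent carboxyl carbon C1 and propyl carbon C6 are the two alkyne carbons of a hex-2-ynoate; C2–C5 come from a tetra-oxygenated butadiene whose middle oxygen (O3) already carries the ring A aroyl group. One Diels–Alder benzannulation with aromatising loss of benzyl alcohol thus builds ring B, places all five substituents and delivers the pyrogallol with O3 acylated and the C2 and C4 hydroxyls free, which removes any need for regioselective acylation of a triol. The diene is the bis(trimethylsilyl) dienol ether of benzyl 2-(2,4-dimethoxy-6-propylbenzoyloxy)acetoacetate; benzyl on both esters lets one hydrogenolysis finish.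

Key step: step 9

Remark on the chemistry: the target is achiral. Ring A is the 2,4-dimethoxy-6-propylbenzoyl ring; ring B is numbered C1 (carboxyl), C2 (OH), C3 (aroyloxy), C4 (OH), C5 (H), C6 (propyl). The double-bond geometry of the two silyl enol ether intermediates is erased in the step that follows each, so they are used as formed.

Design note: both enol oxygens carry trimethylsilyl so that dilute acid alone unmasks the phenols. The ketene-acetal alkoxy group and the ynoate ester are both benzyl, so either aromatisation pathway converges in one hydrogenolysis. The cheap ynoate is used in excess, and a neutral silyl amide scavenges the benzyl alcohol that is released.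

Step 1
Reactants: 1 5-propylresorcinol (divarinol)
Product: 2 1,3-dimethoxy-5-propylbenzene
Conditions: MeI, K2CO3, acetone, reflux
Reagents that add atoms: iodomethane, CI
Why: Williamson ether synthesis, in which K2CO3 deprotonates both phenols and the phenoxides are O-methylated by SN2 on iodomethane, the standard way to resorcinol dimethyl ethers.

Step 2
Reactants: 2 1,3-dimethoxy-5-propylbenzene
Product: 4 2,4-dimethoxy-6-propylbenzaldehyde, via iminium salt 3 (not isolated)
Conditions: POCl3, DMF, 0 °C to 70 °C; then aq NaOAc
Reagents that add atoms: N,N-dimethylformamide, CN(C)C=O; water, O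
Why: Vilsmeier–Haack formylation, in which the chloroiminium electrophile substitutes the ring carbon next to propyl (para to one methoxy, ortho to the other) in preference to the more crowded carbon between the two methoxy groups, and the iminium salt is hydrolysed on work-up; any minor regioisomer should be removable by chromatography at this stage.

Step 3
Reactants: 4 2,4-dimethoxy-6-propylbenzaldehyde
Product: 5 2,4-dimethoxy-6-propylbenzoic acid
Conditions: NaClO2, NaH2PO4, 2-methyl-2-butene, t-BuOH/H2O, rt
Reagents that add atoms: sodium chlorite, [Na+].[O-]Cl=O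
Why: Pinnick oxidation, in which chlorous acid adds to the aldehyde and fragments to the acid while excess 2-methyl-2-butene traps the hypochlorous acid that could otherwise chlorinate the electron-rich ring.

Step 4
Reactants: 6 benzyl acetoacetate
Product: 7 benzyl 2-chloro-3-oxobutanoate
Conditions: SO2Cl2 (1.0 equiv), CH2Cl2, 0 °C to rt
Reagents that add atoms: sulfuryl chloride, ClS(Cl)(=O)=O
Why: Electrophilic α-chlorination of the enol of a β-keto ester with sulfuryl chloride, which should stop at the monochloride with one equivalent at low temperature.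

Step 5
Reactants: 5 2,4-dimethoxy-6-propylbenzoic acid; 7 benzyl 2-chloro-3-oxobutanoate
Product: 8 benzyl 2-[(2,4-dimethoxy-6-propylbenzoyl)oxy]-3-oxobutanoate
Conditions: Et3N, DMF, rt
Reagents that add atoms: none
Why: SN2 O-alkylation of a carboxylate by an α-chloro-β-keto ester, the reaction class used to make 2-acyloxyacetoacetates; the carboxylate oxygen lies outside the reach of the two ortho substituents, so the hindered acid should still alkylate readily.

Step 6
Reactants: 8 benzyl 2-[(2,4-dimethoxy-6-propylbenzoyl)oxy]-3-oxobutanoate
Product: 9 benzyl 2-[(2,4-dimethoxy-6-propylbenzoyl)oxy]-3-(trimethylsilyloxy)but-2-enoate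
Conditions: TMSCl, Et3N, toluene, rt; filtered under argon, used crude
Reagents that add atoms: chlorotrimethylsilane, C[Si](C)(C)Cl
Why: Silyl enol ether formation by amine-mediated enolisation and O-silylation of the ketone carbonyl of the β-keto ester, the first stage of the standard two-stage preparation of 1-alkoxy-1,3-bis(silyloxy)butadienes.

Step 7
Reactants: 9 benzyl 2-[(2,4-dimethoxy-6-propylbenzoyl)oxy]-3-(trimethylsilyloxy)but-2-enoate
Product: 11 [(1E)-1-(benzyloxy)-1,3-bis(trimethylsilyloxy)buta-1,3-dien-2-yl] 2,4-dimethoxy-6-propylbenzoate, via lithium dienolate 10 (not isolated)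
Conditions: LiN(iPr)2 (LDA, 1.05 equiv), THF, −78 °C; then TMSCl, −78 °C to 0 °C; pentane, filtered under argon, used crude
Reagents that add atoms: chlorotrimethylsilane, C[Si](C)(C)Cl
Why: Kinetic γ-deprotonation of the β-silyloxy enoate (vinylogous ester enolate formation) followed by O-silylation gives the silyl ketene acetal, the second stage of the standard bis(silyloxy)diene preparation; the shielded ortho,ortho′-disubstituted aroyl carbonyl and one equivalent of base at low temperature should guard against acyl transfer and benzylic metalation.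

Step 8
Reactants: 12 hex-2-ynoic acid
Product: 13 benzyl hex-2-ynoate
Conditions: BnBr, K2CO3, DMF, rt
Reagents that add atoms: benzyl bromide, BrCc1ccccc1
Why: Carboxylate O-alkylation (SN2) with benzyl bromide, mild enough to leave the conjugated triple bond untouched.

Step 9
Reactants: 11 [(1E)-1-(benzyloxy)-1,3-bis(trimethylsilyloxy)buta-1,3-dien-2-yl] 2,4-dimethoxy-6-propylbenzoate; 13 benzyl hex-2-ynoate
Product: 16 benzyl 3-[(2,4-dimethoxy-6-propylbenzoyl)oxy]-2,4-dihydroxy-6-propylbenzoate, via cycloadduct 14 (not isolated), via bis-silyl aryl ether 15 (not isolated)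
Conditions: 13 (3 equiv), N,O-bis(trimethylsilyl)acetamide (BSA, 1.5 equiv), toluene, 120 °C, sealed tube; then 1 M HCl, THF, 0 °C to rt
Reagents that add atoms: none
Why: The diene, whose HOMO is raised and polarised toward its unsubstituted CH2 terminus by the two ketene-acetal oxygens and the 3-silyloxy group, adds to the ynoate in a polar, asynchronous Diels–Alder reaction in which the CH2 terminus bonds to the propyl-bearing β-carbon (C5–C6) and the ketene-acetal carbon to the α-carbon (C1–C2), giving cyclohexa-1,4-diene 14 with a ketal carbon at C2. Loss of benzyl alcohol across C2 and C5 (trapped by the silyl amide so that it cannot protonate unreacted diene) aromatises 14 to 15, and dilute acid then frees the C2 and C4 phenols. The closest known reaction type is the thermal benzannulation of 1-alkoxy-1,3-bis(silyloxy)butadienes and related trioxygenated dienes with acetylenic esters to resorcylates; the aroyloxy group on the diene is the one untried variation. Ring B is closed in the intermolecular [4+2] mode, both new bonds in one event (in the stepwise limit, 6-exo-trig attack of the allenoate carbon on the dioxycarbenium carbon). No stereocentre survives, since the racemic ketal carbon of 14 becomes an aromatic carbon. The step needs regioselectivity, secured by the match of the largest HOMO coefficient (CH2 terminus) with the largest LUMO coefficient (ynoate β-carbon), which the weakly donating aroyloxy group cannot overturn, and it needs the aroyl group to stay on O3, secured by the shielded ortho,ortho′-disubstituted ring A carbonyl and a base-free work-up.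

Step 10
Reactants: 16 benzyl 3-[(2,4-dimethoxy-6-propylbenzoyl)oxy]-2,4-dihydroxy-6-propylbenzoate
Product: 17 3-[(2,4-dimethoxy-6-propylbenzoyl)oxy]-2,4-dihydroxy-6-propylbenzoic acid (CNP0211929.0)
Conditions: H2 (1 atm), 10% Pd/C, EtOAc, rt
Reagents that add atoms: none
Why: Catalytic hydrogenolysis of the benzyl ester over Pd/C under neutral conditions, which should leave the aryl ester, methyl ethers and phenols intact, avoid the base that could move the acyl group from O3 to a neighbouring hydroxyl, and also cleave any O2 benzyl ether that arises if step 9 loses silanol in place of benzyl alcohol.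

Compound list
1 | 5-propylresorcinol (divarinol) | CCCc1cc(O)cc(O)c1 | starting material
2 | 1,3-dimethoxy-5-propylbenzene | CCCc1cc(OC)cc(OC)c1 | intermediate
3 | N-[(2,4-dimethoxy-6-propylphenyl)methylidene]-N-methylmethanaminium dichlorophosphate | CCCc1cc(OC)cc(OC)c1C=[N+](C)C.[O-]P(=O)(Cl)Cl | intermediate (not isolated)
4 | 2,4-dimethoxy-6-propylbenzaldehyde | CCCc1cc(OC)cc(OC)c1C=O | intermediate
5 | 2,4-dimethoxy-6-propylbenzoic acid | CCCc1cc(OC)cc(OC)c1C(=O)O | intermediate
6 | benzyl acetoacetate | CC(=O)CC(=O)OCc1ccccc1 | starting material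
7 | benzyl 2-chloro-3-oxobutanoate (racemic) | CC(=O)C(Cl)C(=O)OCc1ccccc1 | intermediate
8 | benzyl 2-[(2,4-dimethoxy-6-propylbenzoyl)oxy]-3-oxobutanoate (racemic, labile α-centre) | CCCc1cc(OC)cc(OC)c1C(=O)OC(C(C)=O)C(=O)OCc1ccccc1 | intermediate
9 | benzyl 2-[(2,4-dimethoxy-6-propylbenzoyl)oxy]-3-(trimethylsilyloxy)but-2-enoate (mixture of E and Z isomers, geometry lost in step 7) | CC(O[Si](C)(C)C)=C(OC(=O)c1c(CCC)cc(OC)cc1OC)C(=O)OCc1ccccc1 | intermediate
10 | lithium 1-(benzyloxy)-2-[(2,4-dimethoxy-6-propylbenzoyl)oxy]-3-(trimethylsilyloxy)buta-1,3-dien-1-olate | C=C(O[Si](C)(C)C)C(OC(=O)c1c(CCC)cc(OC)cc1OC)=C([O-])OCc1ccccc1.[Li+] | intermediate (not isolated)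
11 | [(1E)-1-(benzyloxy)-1,3-bis(trimethylsilyloxy)buta-1,3-dien-2-yl] 2,4-dimethoxy-6-propylbenzoate (drawn as 1E; the 1Z isomer serves equally, geometry lost at the ketal carbon) | C=C(O[Si](C)(C)C)/C(OC(=O)c1c(CCC)cc(OC)cc1OC)=C(/OCc1ccccc1)O[Si](C)(C)C | intermediate
12 | hex-2-ynoic acid | CCCC#CC(=O)O | starting material
13 | benzyl hex-2-ynoate | CCCC#CC(=O)OCc1ccccc1 | intermediate
14 | benzyl 6-(benzyloxy)-5-[(2,4-dimethoxy-6-propylbenzoyl)oxy]-2-propyl-4,6-bis(trimethylsilyloxy)cyclohexa-1,4-diene-1-carboxylate (racemic at the ketal carbon) | CCCC1=C(C(=O)OCc2ccccc2)C(OCc2ccccc2)(O[Si](C)(C)C)C(OC(=O)c2c(CCC)cc(OC)cc2OC)=C(O[Si](C)(C)C)C1 | intermediate (not isolated)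
15 | benzyl 3-[(2,4-dimethoxy-6-propylbenzoyl)oxy]-6-propyl-2,4-bis(trimethylsilyloxy)benzoate | CCCc1cc(O[Si](C)(C)C)c(OC(=O)c2c(CCC)cc(OC)cc2OC)c(O[Si](C)(C)C)c1C(=O)OCc1ccccc1 | intermediate (not isolated)
16 | benzyl 3-[(2,4-dimethoxy-6-propylbenzoyl)oxy]-2,4-dihydroxy-6-propylbenzoate | CCCc1cc(OC)cc(OC)c1C(=O)Oc1c(O)cc(CCC)c(C(=O)OCc2ccccc2)c1O | intermediate
17 | 3-[(2,4-dimethoxy-6-propylbenzoyl)oxy]-2,4-dihydroxy-6-propylbenzoic acid | CCCc1cc(OC)cc(OC)c1C(=O)Oc1c(O)cc(CCC)c(C(=O)O)c1O | target

Total step count: 10.
Longest linear sequence: 8 steps (steps 1, 2, 3, 5, 6, 7, 9, 10).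

Steps most likely to fail

Step 9. The diene may be used up by desilylation or by silyl and acyl shifts faster than it adds to the slow, β-alkylated ynoate, or the regiochemical bias may erode. The fallback sets out from acid 5 and comes back at target 17. It takes ring B from a preformed pyrogallol and distinguishes its oxygens by acidity and chelation.
- Purchased 2,6-dimethoxy-4-propylphenol F1 is demethylated (BBr3, CH2Cl2) to 5-propylbenzene-1,2,3-triol F2.
- Kolbe–Schmitt carboxylation (KHCO3, CO2, heat) next to an outer hydroxyl should give 2,3,4-trihydroxy-6-propylbenzoic acid F3.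
- Two equivalents of BnBr with KHCO3 in DMF should benzylate the carboxylate and the most acidic phenol (O4, para to the ester), giving benzyl 4-(benzyloxy)-2,3-dihydroxy-6-propylbenzoate F4.
- Acid 5 is converted with oxalyl chloride and catalytic DMF into 2,4-dimethoxy-6-propylbenzoyl chloride F5.
- F5 should acylate the O3 hydroxyl of F4 (Et3N, DMAP, CH2Cl2), because the O2 hydroxyl is held in a hydrogen bond to the ester carbonyl. This gives benzyl 4-(benzyloxy)-3-[(2,4-dimethoxy-6-propylbenzoyl)oxy]-2-hydroxy-6-propylbenzoate F6.
- Hydrogenolysis (H2, Pd/C, EtOAc) of both benzyl groups then gives 17.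

Step 7. The amide base may deprotonate the benzylic CH2 of the ortho-propyl group, the lithium dienolate may pass the aroyl group from oxygen to oxygen before it is silylated, or silylation may occur at the γ-carbon. The fallback sets out from keto ester 8 and comes back at diene 11. It replaces strong-base deprotonation by soft enolisation: TMSOTf (2.2 equiv) and Et3N in Et2O at 0 °C should silylate both enolisable positions in one operation, as is known for β-dicarbonyl compounds, so that no charged enolate is formed. This fallback makes no new compound (F0).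

Step 5. The amine or carboxylate may enolise the chloro keto ester, which would slow the substitution and open self-condensation, or the product may lose its acetyl group by retro-Claisen cleavage. The fallback sets out from benzyl acetoacetate 6 and acid 5 and comes back at keto ester 8. Diazo transfer to 6 (p-acetamidobenzenesulfonyl azide, Et3N, MeCN) gives benzyl 2-diazo-3-oxobutanoate F7. O–H insertion of its rhodium carbenoid into acid 5, catalysed by Rh2(OAc)4 in CH2Cl2 at reflux, a known route to 2-acyloxy-β-keto esters, then gives 8 under neutral conditions.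

Further compounds
F1 | step 9 | 2,6-dimethoxy-4-propylphenol (purchased) | CCCc1cc(OC)c(O)c(OC)c1
F2 | step 9 | 5-propylbenzene-1,2,3-triol | CCCc1cc(O)c(O)c(O)c1
F3 | step 9 | 2,3,4-trihydroxy-6-propylbenzoic acid | CCCc1cc(O)c(O)c(O)c1C(=O)O
F4 | step 9 | benzyl 4-(benzyloxy)-2,3-dihydroxy-6-propylbenzoate | CCCc1cc(OCc2ccccc2)c(O)c(O)c1C(=O)OCc1ccccc1
F5 | step 9 | 2,4-dimethoxy-6-propylbenzoyl chloride | CCCc1cc(OC)cc(OC)c1C(Cl)=O
F6 | step 9 | benzyl 4-(benzyloxy)-3-[(2,4-dimethoxy-6-propylbenzoyl)oxy]-2-hydroxy-6-propylbenzoate | CCCc1cc(OC)cc(OC)c1C(=O)Oc1c(OCc2ccccc2)cc(CCC)c(C(=O)OCc2ccccc2)c1O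
F0 | step 7 | none | none
F7 | step 5 | benzyl 2-diazo-3-oxobutanoate | CC(=O)C(=[N+]=[N-])C(=O)OCc1ccccc1
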